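**Plan**

- Retrosynthesis: cut first the C4–O acyl bond (dienoic acid plus C4 alcohol), then the C1–CH2 bond of the acrolein side chain (radical allylation of a 1,1-dichloro enone), then excise C3 (bonds C2–C3 and C3–C3a, one CH2 from diazomethane), then C1–C7a and C2–C3a (dichloroketene [2+2]), and last the cyclohexene ring (acetoacetate/enone annulation).
- Enabling feature: in the indenone core (C1 chain carbon, C2 ketone, C3=C3a alkene, C4 acyloxy, C7 carboxyl, C7a methyl) the five-membered ring without C3 is a cyclobutanone C1–C2–C3a–C7a fused across C3a–C7a to the six-membered ring. That is the ketene adduct of a reduced Hagemann-type ester which already carries the C4 oxygen, the C7 ester and the C7a methyl.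
- Forward order: six-membered ring (annulation), four-membered ring ([2+2]), five-membered ring (one-carbon ring expansion), C3=C3a (Saegusa–Ito), side chain at C1 (allylation, dechlorination), acyl group at C4, ester cleavage.
- Stereochemistry: C4 and C7 come from an enzymatic ketone reduction with dynamic resolution of the labile ester-bearing centre. C7a comes from ketene addition anti to both ring substituents, and C1 from protonation of a zinc enolate anti to the angular methyl. C6 of the acyl chain comes from (R)-2-methylbutanoic acid, and its two E alkenes from stabilised ylide and phosphonate olefinations.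

Key step: step 5

Assumption: diazomethane is used as a freshly distilled ethereal solution made from commercial N-methyl-N-nitroso-p-toluenesulfonamide and KOH, and the ketoreductase is taken from a commercial screening panel; neither preparation is counted as a step.

Remarks: bicyclic compounds carry indene numbering; the monocyclic precursors carry cyclohexene numbering (C1 ester carbon, C4 carbinol carbon, which become C7 and C4). TBS = tert-butyldimethylsilyl, TMS = trimethylsilyl. The target is (1R,4S,7R,7aS) in the core and (2E,4E,6R) in the acyl chain.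

**Route**

Step 1
Reactants: 1 tert-butyl acetoacetate; 2 methyl vinyl ketone
Product: 4 tert-butyl (±)-2-methyl-4-oxocyclohex-2-ene-1-carboxylate, via tert-butyl 2-acetyl-5-oxohexanoate 3 (not isolated)
Conditions: t-BuOK (cat.), t-BuOH, 0 → 25 °C; then pyrrolidine (0.2 equiv), AcOH (0.2 equiv), 25 → 60 °C
Reagents that add atoms: none
Why: Base-catalysed Michael addition of the acetoacetate to the enone, followed by amine-mediated intramolecular aldol condensation of the side-chain methyl ketone onto the acetoacetate carbonyl (Robinson-type annulation, the methyl vinyl ketone route to Hagemann's ester), should give the vinylogous β-keto ester as a racemate, which is acceptable because its C1 centre is epimerisable.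

Step 2
Reactants: 4 tert-butyl (±)-2-methyl-4-oxocyclohex-2-ene-1-carboxylate
Product: 5 tert-butyl (1R,4S)-4-hydroxy-2-methylcyclohex-2-ene-1-carboxylate (cis)
Conditions: ketoreductase (panel-selected), NADP+ (cat.), i-PrOH (10 vol %), potassium phosphate buffer pH 8, 30 °C
Reagents that add atoms: none
Why: Ketoreductase reduction of the enone carbonyl is expected to accept the (1R)-ketone and deliver hydride to one face of C4 (giving 4S), while the unreacted (1S)-ketone, whose C1 is α to the ester and γ to the enone, epimerises through its dienolate in the mildly basic buffer (dynamic kinetic resolution), so that the enzyme sets C4 directly and C1 by substrate selection.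

Step 3
Reactants: 5 tert-butyl (1R,4S)-4-hydroxy-2-methylcyclohex-2-ene-1-carboxylate
Product: 6 tert-butyl (1R,4S)-4-[(tert-butyldimethylsilyl)oxy]-2-methylcyclohex-2-ene-1-carboxylate
Conditions: TBSCl, imidazole, DMF, 25 °C
Reagents that add atoms: tert-butyldimethylsilyl chloride CC(C)(C)[Si](C)(C)Cl
Why: Imidazole-promoted silylation of the secondary allylic alcohol gives an ether that tolerates zinc, diazomethane, enolate and radical conditions and adds bulk to the upper face of the alkene.

Step 4
Reactants: 6 tert-butyl (1R,4S)-4-[(tert-butyldimethylsilyl)oxy]-2-methylcyclohex-2-ene-1-carboxylate; 7 trichloroacetyl chloride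
Product: 9 tert-butyl (1R,2R,5S,6S)-5-[(tert-butyldimethylsilyl)oxy]-8,8-dichloro-1-methyl-7-oxobicyclo[4.2.0]octane-2-carboxylate, via dichloroketene 8 (not isolated)
Conditions: zinc–copper couple, Et2O–DME, 25 °C, slow addition of 7, ultrasound
Reagents that add atoms: none
Why: Dichloroketene, formed by zinc dechlorination of 7, should undergo thermal [2+2] cycloaddition across C2=C3 from the face opposite the pseudoaxial ester (held there by allylic strain with the ring methyl) and the silyloxy group, its carbonyl carbon bonding to the less substituted C3 and its CCl2 carbon to the methyl-bearing C2, which sets the quaternary centre (later C7a) and the cis ring fusion.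

Step 5
Reactants: 9 tert-butyl (1R,2R,5S,6S)-5-[(tert-butyldimethylsilyl)oxy]-8,8-dichloro-1-methyl-7-oxobicyclo[4.2.0]octane-2-carboxylate; 10 diazomethane
Product: 11 tert-butyl (3aS,4S,7R,7aR)-4-[(tert-butyldimethylsilyl)oxy]-1,1-dichloro-7a-methyl-2-oxooctahydro-1H-indene-7-carboxylate
Conditions: CH2N2 (ca. 2 equiv), Et2O–MeOH, 0 → 25 °C; AcOH quench
Reagents that add atoms: none
Why: Diazomethane adds as a carbon nucleophile to the strained, chlorine-activated cyclobutanone carbonyl to give a diazonium betaine, and loss of N2 is accompanied by a 1,2-shift of one α-carbon onto the new CH2 (Tiffeneau–Demjanov/Büchner–Curtius–Schlotterbeck-type homologation, the established ring expansion of dichloroketene cycloadducts to 2,2-dichlorocyclopentanones). The five-membered ring is therefore closed not by a cyclisation but by enlargement of the four-membered ring, the CH2 (C3) entering between C2 and C3a so that the C2–C3 and C3–C3a bonds form in one operation. No stereocentre is created: C3a migrates with retention and C4, C7 and C7a are spectators. The selectivity needed is migration of the ring-fusion CH (C3a) and not of the CCl2 carbon, and the two chlorines secure it because they make C1 a poor migrating group. The same chlorines make the carbonyl electrophilic enough to react near 0 °C, whereas the less strained and more hindered product ketone should react much more slowly, so a second insertion is not expected if a large excess of reagent is avoided. Spiro-oxirane formation, the usual side path of ketone–diazomethane reactions, is disfavoured here because only the ring expansion relieves the cyclobutanone strain.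

Step 6
Reactants: 11 tert-butyl (3aS,4S,7R,7aR)-4-[(tert-butyldimethylsilyl)oxy]-1,1-dichloro-7a-methyl-2-oxooctahydro-1H-indene-7-carboxylate
Product: 13 tert-butyl (4S,7R,7aS)-4-[(tert-butyldimethylsilyl)oxy]-1,1-dichloro-7a-methyl-2-oxo-2,4,5,6,7,7a-hexahydro-1H-indene-7-carboxylate, via trimethylsilyl enol ether 12 (not isolated)
Conditions: LiHMDS, TMSCl (in situ), THF, −78 °C; pentane filtration, evaporation; then Pd(OAc)2 (1.1 equiv), MeCN, 25 °C
Reagents that add atoms: none
Why: Because C1 carries two chlorines the ketone can enolise only towards C3, and Saegusa–Ito oxidation of the trapped silyl enol ether (palladation at C3 by divalent palladium, then syn β-hydride elimination of the C3a hydrogen on the convex face of the cis-fused bicycle) should give the C3=C3a enone regiospecifically, removing the C3a stereocentre that the target does not have, while the low-temperature in situ silylation avoids Favorskii-type loss of chloride and spares the tert-butyl ester.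

Step 7
Reactants: 14 2-methylenepropane-1,3-diol
Product: 15 2-{[(tert-butyldimethylsilyl)oxy]methyl}prop-2-en-1-ol
Conditions: NaH (1.0 equiv), THF, 0 °C; TBSCl (1.0 equiv), 25 °C
Reagents that add atoms: tert-butyldimethylsilyl chloride CC(C)(C)[Si](C)(C)Cl
Why: One equivalent of NaH gives the sparingly soluble monosodium alkoxide of the symmetrical diol, which is silylated once (monoprotection of a symmetrical diol through its monoalkoxide).

Step 8
Reactants: 15 2-{[(tert-butyldimethylsilyl)oxy]methyl}prop-2-en-1-ol
Product: 17 tert-butyldimethyl({2-[(tributylstannyl)methyl]prop-2-en-1-yl}oxy)silane, via allylic mesylate 16 (not isolated)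
Conditions: n-BuLi, THF, −78 °C; MsCl; then Bu3SnLi (from Bu3SnH and LDA), −78 → 0 °C
Reagents that add atoms: tributyltin hydride CCCC[SnH](CCCC)CCCC
Why: Nucleophilic displacement of the allylic mesylate by the stannyl anion gives the 2-substituted allylstannane, the direct and the allylically transposed substitution leading to the same product.

Step 9
Reactants: 13 tert-butyl (4S,7R,7aS)-4-[(tert-butyldimethylsilyl)oxy]-1,1-dichloro-7a-methyl-2-oxo-2,4,5,6,7,7a-hexahydro-1H-indene-7-carboxylate; 17 tert-butyldimethyl({2-[(tributylstannyl)methyl]prop-2-en-1-yl}oxy)silane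
Product: 18 tert-butyl (4S,7R,7aS)-4-[(tert-butyldimethylsilyl)oxy]-1-(2-{[(tert-butyldimethylsilyl)oxy]methyl}prop-2-en-1-yl)-1-chloro-7a-methyl-2-oxo-2,4,5,6,7,7a-hexahydro-1H-indene-7-carboxylate (C1 epimers)
Conditions: 17 (2 equiv), AIBN (0.2 equiv, in portions), benzene, 80 °C
Reagents that add atoms: none
Why: In this Keck radical allylation the stannyl radical abstracts a chlorine from the doubly activated C1, the electrophilic α-chloro-α-keto radical adds to the terminal CH2 of the electron-rich allylstannane and β-scission releases the chain-carrying Bu3Sn radical, the remaining tertiary, neopentyl chloride being expected to react more slowly; the C1 configuration is irrelevant because step 10 makes C1 trigonal again.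

Step 10
Reactants: 18 tert-butyl (4S,7R,7aS)-4-[(tert-butyldimethylsilyl)oxy]-1-(2-{[(tert-butyldimethylsilyl)oxy]methyl}prop-2-en-1-yl)-1-chloro-7a-methyl-2-oxo-2,4,5,6,7,7a-hexahydro-1H-indene-7-carboxylate
Product: 19 tert-butyl (1R,4S,7R,7aS)-4-[(tert-butyldimethylsilyl)oxy]-1-(2-{[(tert-butyldimethylsilyl)oxy]methyl}prop-2-en-1-yl)-7a-methyl-2-oxo-2,4,5,6,7,7a-hexahydro-1H-indene-7-carboxylate
Conditions: Zn dust, AcOH, THF, 0 → 25 °C
Reagents that add atoms: none
Why: Zinc inserts into the remaining α-keto C–Cl bond and acetic acid protonates the transient zinc dienolate at C1 (reductive dehalogenation of an α-halo ketone), the proton being expected to arrive on the face opposite the axial angular methyl at C7a so that the side chain ends up cis to that methyl (1R), which should also be the more stable epimer because the alternative sets the chain against the C7 ring carbon.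

Step 11
Reactants: 19 tert-butyl (1R,4S,7R,7aS)-4-[(tert-butyldimethylsilyl)oxy]-1-(2-{[(tert-butyldimethylsilyl)oxy]methyl}prop-2-en-1-yl)-7a-methyl-2-oxo-2,4,5,6,7,7a-hexahydro-1H-indene-7-carboxylate
Product: 20 tert-butyl (1R,4S,7R,7aS)-4-hydroxy-1-[2-(hydroxymethyl)prop-2-en-1-yl]-7a-methyl-2-oxo-2,4,5,6,7,7a-hexahydro-1H-indene-7-carboxylate
Conditions: HF·pyridine, pyridine, THF, 0 → 25 °C
Reagents that add atoms: none
Why: Fluoride-mediated Si–O cleavage removes the primary and the secondary silyl ether in one operation under buffered, weakly acidic conditions that should leave the tert-butyl ester, the γ-hydroxy enone and the epimerisable C1 untouched.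

Step 12
Reactants: 20 tert-butyl (1R,4S,7R,7aS)-4-hydroxy-1-[2-(hydroxymethyl)prop-2-en-1-yl]-7a-methyl-2-oxo-2,4,5,6,7,7a-hexahydro-1H-indene-7-carboxylate
Product: 21 tert-butyl (1R,4S,7R,7aS)-1-(2-formylprop-2-en-1-yl)-4-hydroxy-7a-methyl-2-oxo-2,4,5,6,7,7a-hexahydro-1H-indene-7-carboxylate
Conditions: TEMPO (0.1 equiv), PhI(OAc)2 (1.1 equiv), CH2Cl2, 25 °C
Reagents that add atoms: none
Why: Oxoammonium oxidation (TEMPO with PhI(OAc)2 as terminal oxidant) is strongly biased towards unhindered primary alcohols, so the primary allylic alcohol should give the enal while the axial secondary C4 alcohol next to the electron-poor enone remains.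

Step 13
Reactants: 22 (R)-2-methylbutanoic acid
Product: 23 (R)-2-methylbutan-1-ol
Conditions: LiAlH4, Et2O, 0 °C → reflux; aqueous NaOH work-up
Reagents that add atoms: none
Why: Hydride reduction of the carboxylic acid to the primary alcohol does not involve the α-stereocentre, which is not enolised under these conditions.

Step 14
Reactants: 23 (R)-2-methylbutan-1-ol
Product: 25 (2E,4R)-2,4-dimethylhex-2-enal, via (R)-2-methylbutanal 24 (not isolated)
Conditions: TEMPO (cat.), KBr (cat.), NaOCl, NaHCO3, CH2Cl2–H2O, 0 °C; dried organic phase, then Ph3P=C(Me)CHO, toluene, 80 °C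
Reagents that add atoms: 2-(triphenylphosphoranylidene)propanal CC(C=O)=P(c1ccccc1)(c1ccccc1)c1ccccc1
Why: Buffered TEMPO/hypochlorite oxidation gives the volatile α-chiral aldehyde without a base able to enolise it, and Wittig olefination with the stabilised formyl ylide should give the (E)-α-methyl enal, the conjugated α-branched product being much less reactive towards a second olefination.

Step 15
Reactants: 25 (2E,4R)-2,4-dimethylhex-2-enal
Product: 26 ethyl (2E,4E,6R)-4,6-dimethylocta-2,4-dienoate
Conditions: (EtO)2P(O)CH2CO2Et, NaH, THF, 0 → 25 °C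
Reagents that add atoms: triethyl phosphonoacetate CCOC(=O)CP(=O)(OCC)OCC
Why: Horner–Wadsworth–Emmons olefination with the preformed sodium phosphonate should give the (2E) alkene with the usual selectivity of stabilised phosphonates, the anion being too weak a base to deprotonate the allylic C6 stereocentre.

Step 16
Reactants: 26 ethyl (2E,4E,6R)-4,6-dimethylocta-2,4-dienoate
Product: 27 (2E,4E,6R)-4,6-dimethylocta-2,4-dienoic acid
Conditions: LiOH, THF–MeOH–H2O, 25 °C; then 1 M HCl
Reagents that add atoms: lithium hydroxide [Li+].[OH-]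
Why: Saponification of the ethyl ester proceeds by acyl substitution and leaves the diene geometry and the remote C6 centre unchanged.

Step 17
Reactants: 21 tert-butyl (1R,4S,7R,7aS)-1-(2-formylprop-2-en-1-yl)-4-hydroxy-7a-methyl-2-oxo-2,4,5,6,7,7a-hexahydro-1H-indene-7-carboxylate; 27 (2E,4E,6R)-4,6-dimethylocta-2,4-dienoic acid
Product: 29 tert-butyl (1R,4S,7R,7aS)-4-{[(2E,4E,6R)-4,6-dimethylocta-2,4-dienoyl]oxy}-1-(2-formylprop-2-en-1-yl)-7a-methyl-2-oxo-2,4,5,6,7,7a-hexahydro-1H-indene-7-carboxylate, via mixed anhydride 28 (not isolated)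
Conditions: 27, 2,4,6-Cl3C6H2COCl, Et3N, toluene, 25 °C; then 21, DMAP, 25 → 40 °C
Reagents that add atoms: none
Why: In this Yamaguchi esterification the mixed anhydride passes the dienoyl group through its acylpyridinium to the hindered C4 alcohol without touching the C4–O bond (retention), and the α-substituted acrolein unit, having no α-hydrogen, cannot turn over in amine-triggered Baylis–Hillman-type reactions.

Step 18
Reactants: 29 tert-butyl (1R,4S,7R,7aS)-4-{[(2E,4E,6R)-4,6-dimethylocta-2,4-dienoyl]oxy}-1-(2-formylprop-2-en-1-yl)-7a-methyl-2-oxo-2,4,5,6,7,7a-hexahydro-1H-indene-7-carboxylate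
Product: 30 (1R,4S,7R,7aS)-4-{[(2E,4E,6R)-4,6-dimethylocta-2,4-dienoyl]oxy}-1-(2-formylprop-2-en-1-yl)-7a-methyl-2-oxo-2,4,5,6,7,7a-hexahydro-1H-indene-7-carboxylic acid
Conditions: TFA–CH2Cl2 (1:4), 0 °C
Reagents that add atoms: none
Why: Acidolysis of the tert-butyl ester by alkyl–oxygen cleavage (loss of 2-methylpropene) frees the C7 acid without base, so the dienoate ester, the enal, the γ-acyloxy enone and the C1 centre should survive.

**Compound list**

1 | tert-butyl acetoacetate | CC(=O)CC(=O)OC(C)(C)C | starting material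
2 | methyl vinyl ketone | C=CC(C)=O | starting material
3 | tert-butyl 2-acetyl-5-oxohexanoate (racemic, formed in the flask) | CC(=O)CCC(C(C)=O)C(=O)OC(C)(C)C | intermediate
4 | tert-butyl (±)-2-methyl-4-oxocyclohex-2-ene-1-carboxylate | CC1=CC(=O)CCC1C(=O)OC(C)(C)C | intermediate
5 | tert-butyl (1R,4S)-4-hydroxy-2-methylcyclohex-2-ene-1-carboxylate | CC1=C[C@@H](O)CC[C@H]1C(=O)OC(C)(C)C | intermediate
6 | tert-butyl (1R,4S)-4-[(tert-butyldimethylsilyl)oxy]-2-methylcyclohex-2-ene-1-carboxylate | CC1=C[C@@H](O[Si](C)(C)C(C)(C)C)CC[C@H]1C(=O)OC(C)(C)C | intermediate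
7 | trichloroacetyl chloride | O=C(Cl)C(Cl)(Cl)Cl | starting material
8 | dichloroketene (formed in the flask) | O=C=C(Cl)Cl | intermediate
9 | tert-butyl (1R,2R,5S,6S)-5-[(tert-butyldimethylsilyl)oxy]-8,8-dichloro-1-methyl-7-oxobicyclo[4.2.0]octane-2-carboxylate | O=C1[C@@H]2[C@@H](O[Si](C)(C)C(C)(C)C)CC[C@@H](C(=O)OC(C)(C)C)[C@]2(C)C1(Cl)Cl | intermediate
10 | diazomethane | C=[N+]=[N-] | starting material
11 | tert-butyl (3aS,4S,7R,7aR)-4-[(tert-butyldimethylsilyl)oxy]-1,1-dichloro-7a-methyl-2-oxooctahydro-1H-indene-7-carboxylate | O=C1C[C@@H]2[C@@H](O[Si](C)(C)C(C)(C)C)CC[C@@H](C(=O)OC(C)(C)C)[C@]2(C)C1(Cl)Cl | intermediate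
12 | tert-butyl (3aS,4S,7R,7aR)-4-[(tert-butyldimethylsilyl)oxy]-1,1-dichloro-7a-methyl-2-[(trimethylsilyl)oxy]-3a,4,5,6,7,7a-hexahydro-1H-indene-7-carboxylate (formed in the flask) | C[Si](C)(C)OC1=C[C@@H]2[C@@H](O[Si](C)(C)C(C)(C)C)CC[C@@H](C(=O)OC(C)(C)C)[C@]2(C)C1(Cl)Cl | intermediate
13 | tert-butyl (4S,7R,7aS)-4-[(tert-butyldimethylsilyl)oxy]-1,1-dichloro-7a-methyl-2-oxo-2,4,5,6,7,7a-hexahydro-1H-indene-7-carboxylate | O=C1C=C2[C@@H](O[Si](C)(C)C(C)(C)C)CC[C@@H](C(=O)OC(C)(C)C)[C@]2(C)C1(Cl)Cl | intermediate
14 | 2-methylenepropane-1,3-diol | C=C(CO)CO | starting material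
15 | 2-{[(tert-butyldimethylsilyl)oxy]methyl}prop-2-en-1-ol | C=C(CO)CO[Si](C)(C)C(C)(C)C | intermediate
16 | 2-{[(tert-butyldimethylsilyl)oxy]methyl}prop-2-en-1-yl methanesulfonate (formed in the flask) | C=C(COS(C)(=O)=O)CO[Si](C)(C)C(C)(C)C | intermediate
17 | tert-butyldimethyl({2-[(tributylstannyl)methyl]prop-2-en-1-yl}oxy)silane | C=C(C[Sn](CCCC)(CCCC)CCCC)CO[Si](C)(C)C(C)(C)C | intermediate
18 | tert-butyl (4S,7R,7aS)-4-[(tert-butyldimethylsilyl)oxy]-1-(2-{[(tert-butyldimethylsilyl)oxy]methyl}prop-2-en-1-yl)-1-chloro-7a-methyl-2-oxo-2,4,5,6,7,7a-hexahydro-1H-indene-7-carboxylate (both C1 epimers) | C=C(CO[Si](C)(C)C(C)(C)C)CC1(Cl)C(=O)C=C2[C@@H](O[Si](C)(C)C(C)(C)C)CC[C@@H](C(=O)OC(C)(C)C)[C@@]21C | intermediate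
19 | tert-butyl (1R,4S,7R,7aS)-4-[(tert-butyldimethylsilyl)oxy]-1-(2-{[(tert-butyldimethylsilyl)oxy]methyl}prop-2-en-1-yl)-7a-methyl-2-oxo-2,4,5,6,7,7a-hexahydro-1H-indene-7-carboxylate | C=C(CO[Si](C)(C)C(C)(C)C)C[C@H]1C(=O)C=C2[C@@H](O[Si](C)(C)C(C)(C)C)CC[C@@H](C(=O)OC(C)(C)C)[C@@]21C | intermediate
20 | tert-butyl (1R,4S,7R,7aS)-4-hydroxy-1-[2-(hydroxymethyl)prop-2-en-1-yl]-7a-methyl-2-oxo-2,4,5,6,7,7a-hexahydro-1H-indene-7-carboxylate | C=C(CO)C[C@H]1C(=O)C=C2[C@@H](O)CC[C@@H](C(=O)OC(C)(C)C)[C@@]21C | intermediate
21 | tert-butyl (1R,4S,7R,7aS)-1-(2-formylprop-2-en-1-yl)-4-hydroxy-7a-methyl-2-oxo-2,4,5,6,7,7a-hexahydro-1H-indene-7-carboxylate | C=C(C=O)C[C@H]1C(=O)C=C2[C@@H](O)CC[C@@H](C(=O)OC(C)(C)C)[C@@]21C | intermediate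
22 | (R)-2-methylbutanoic acid | CC[C@@H](C)C(=O)O | starting material
23 | (R)-2-methylbutan-1-ol | OC[C@H](C)CC | intermediate
24 | (R)-2-methylbutanal (formed in the flask) | O=C[C@H](C)CC | intermediate
25 | (2E,4R)-2,4-dimethylhex-2-enal | O=C/C(C)=C/[C@H](C)CC | intermediate
26 | ethyl (2E,4E,6R)-4,6-dimethylocta-2,4-dienoate | CCOC(=O)/C=C/C(C)=C/[C@H](C)CC | intermediate
27 | (2E,4E,6R)-4,6-dimethylocta-2,4-dienoic acid | OC(=O)/C=C/C(C)=C/[C@H](C)CC | intermediate
28 | (2E,4E,6R)-4,6-dimethylocta-2,4-dienoic 2,4,6-trichlorobenzoic anhydride (formed in the flask) | O=C(OC(=O)c1c(Cl)cc(Cl)cc1Cl)/C=C/C(C)=C/[C@H](C)CC | intermediate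
29 | tert-butyl (1R,4S,7R,7aS)-4-{[(2E,4E,6R)-4,6-dimethylocta-2,4-dienoyl]oxy}-1-(2-formylprop-2-en-1-yl)-7a-methyl-2-oxo-2,4,5,6,7,7a-hexahydro-1H-indene-7-carboxylate | C=C(C=O)C[C@H]1C(=O)C=C2[C@@H](OC(=O)/C=C/C(C)=C/[C@H](C)CC)CC[C@@H](C(=O)OC(C)(C)C)[C@@]21C | intermediate
30 | (1R,4S,7R,7aS)-4-{[(2E,4E,6R)-4,6-dimethylocta-2,4-dienoyl]oxy}-1-(2-formylprop-2-en-1-yl)-7a-methyl-2-oxo-2,4,5,6,7,7a-hexahydro-1H-indene-7-carboxylic acid | C=C(C=O)C[C@H]1C(=O)C=C2[C@@H](OC(=O)/C=C/C(C)=C/[C@H](C)CC)CC[C@@H](C(=O)O)[C@@]21C | target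

**Step count**

Total: 18 steps. Longest linear sequence: 12 steps (1, 2, 3, 4, 5, 6, 9, 10, 11, 12, 17, 18). The stannane takes 2 steps (7, 8) and the dienoic acid 4 steps (13–16).

**Steps most likely to fail, with fallbacks**

Step 2 (enzymatic reduction). The enzyme may discriminate the two C1 epimers of the ketone too weakly, or C1 may epimerise too slowly in the buffer, so that the trans alcohol accumulates or conversion stalls near one half. The fallback sets out from 4 and replaces the biocatalytic resolution by a chemical reduction and a classical resolution. Luche reduction (NaBH4, CeCl3·7H2O, MeOH, −78 °C) should give mainly the racemic cis alcohol, (±)-cis-tert-butyl 4-hydroxy-2-methylcyclohex-2-ene-1-carboxylate F1, because the ester is held pseudoaxial next to the ring methyl and hydride enters anti to it. Acylation with (1S)-camphanic chloride (pyridine, DMAP, CH2Cl2) would give two diastereomers, the camphanate of the (1R,4S) alcohol F2 and the camphanate of the (1S,4R) alcohol F3, to be separated by crystallisation or chromatography. Methanolysis of F2 (K2CO3, MeOH, 0 °C) comes back to the route at 5.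

Step 4 (ketene cycloaddition). The trisubstituted alkene is flanked by two substituted allylic carbons and inductively deactivated by the silyloxy group, so it may add the short-lived ketene too slowly and the ketene may oligomerise instead. The fallback sets out from 6 and uses a more electrophilic two-carbon partner, then installs the chlorines afterwards. The keteniminium salt from N,N-dimethylacetamide, Tf2O and 2,4,6-collidine (1,2-dichloroethane, reflux) should add with the same regiochemistry and facial sense to give the cyclobutaniminium triflate F4. Aqueous NaHCO3 would hydrolyse it to the chlorine-free cyclobutanone, tert-butyl (1R,2R,5S,6S)-5-[(tert-butyldimethylsilyl)oxy]-1-methyl-7-oxobicyclo[4.2.0]octane-2-carboxylate F5. Two rounds of kinetic enolisation at the CH2 group and chlorination (LiHMDS, then N-chlorosuccinimide, THF, −78 °C), passing through the 8-monochloro ketone F6, come back to the route at 9.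

Step 9 (radical allylation). Chlorine abstraction from the gem-dichloride may be slow relative to chain termination, or the monoallyl product may be allylated a second time. The fallback sets out from 13 and attaches the side chain by enolate alkylation instead. Exhaustive dechlorination (Zn, AcOH, 60 °C) should give the chlorine-free enone, tert-butyl (4S,7R,7aS)-4-[(tert-butyldimethylsilyl)oxy]-7a-methyl-2-oxo-2,4,5,6,7,7a-hexahydro-1H-indene-7-carboxylate F7. Kinetic deprotonation at C1 (LDA, THF, −78 °C) and alkylation with {[2-(bromomethyl)prop-2-en-1-yl]oxy}(tert-butyl)dimethylsilane F8 (from 15 with CBr4 and PPh3) should occur anti to the angular methyl and give the (1S) epimer of 19, F9. Equilibration with DBU (CH2Cl2, 25 °C), expected to favour the chain cis to the angular methyl, comes back to the route at 19.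

**Further compounds**

F1 | step 2 | (±)-cis-tert-butyl 4-hydroxy-2-methylcyclohex-2-ene-1-carboxylate (racemate, one enantiomer drawn) | CC1=C[C@@H](O)CC[C@H]1C(=O)OC(C)(C)C
F2 | step 2 | (1S,4R)-4-(tert-butoxycarbonyl)-3-methylcyclohex-2-en-1-yl (1S,4R)-4,7,7-trimethyl-3-oxo-2-oxabicyclo[2.2.1]heptane-1-carboxylate | CC1=C[C@@H](OC(=O)[C@@]23CC[C@@](C)(C(=O)O2)C3(C)C)CC[C@H]1C(=O)OC(C)(C)C
F3 | step 2 | (1R,4S)-4-(tert-butoxycarbonyl)-3-methylcyclohex-2-en-1-yl (1S,4R)-4,7,7-trimethyl-3-oxo-2-oxabicyclo[2.2.1]heptane-1-carboxylate | CC1=C[C@H](OC(=O)[C@@]23CC[C@@](C)(C(=O)O2)C3(C)C)CC[C@@H]1C(=O)OC(C)(C)C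
F4 | step 4 | N-[(1R,2R,5S,6R)-2-(tert-butoxycarbonyl)-5-[(tert-butyldimethylsilyl)oxy]-1-methylbicyclo[4.2.0]octan-7-ylidene]-N-methylmethanaminium triflate | C[N+](C)=C1[C@@H]2[C@@H](O[Si](C)(C)C(C)(C)C)CC[C@@H](C(=O)OC(C)(C)C)[C@]2(C)C1.[O-]S(=O)(=O)C(F)(F)F
F5 | step 4 | tert-butyl (1R,2R,5S,6S)-5-[(tert-butyldimethylsilyl)oxy]-1-methyl-7-oxobicyclo[4.2.0]octane-2-carboxylate | O=C1[C@@H]2[C@@H](O[Si](C)(C)C(C)(C)C)CC[C@@H](C(=O)OC(C)(C)C)[C@]2(C)C1
F6 | step 4 | tert-butyl (1R,2R,5S,6S)-5-[(tert-butyldimethylsilyl)oxy]-8-chloro-1-methyl-7-oxobicyclo[4.2.0]octane-2-carboxylate (C8 epimers) | O=C1[C@@H]2[C@@H](O[Si](C)(C)C(C)(C)C)CC[C@@H](C(=O)OC(C)(C)C)[C@]2(C)C1Cl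
F7 | step 9 | tert-butyl (4S,7R,7aS)-4-[(tert-butyldimethylsilyl)oxy]-7a-methyl-2-oxo-2,4,5,6,7,7a-hexahydro-1H-indene-7-carboxylate | O=C1C=C2[C@@H](O[Si](C)(C)C(C)(C)C)CC[C@@H](C(=O)OC(C)(C)C)[C@]2(C)C1
F8 | step 9 | {[2-(bromomethyl)prop-2-en-1-yl]oxy}(tert-butyl)dimethylsilane | C=C(CBr)CO[Si](C)(C)C(C)(C)C
F9 | step 9 | tert-butyl (1S,4S,7R,7aS)-4-[(tert-butyldimethylsilyl)oxy]-1-(2-{[(tert-butyldimethylsilyl)oxy]methyl}prop-2-en-1-yl)-7a-methyl-2-oxo-2,4,5,6,7,7a-hexahydro-1H-indene-7-carboxylate | C=C(CO[Si](C)(C)C(C)(C)C)C[C@@H]1C(=O)C=C2[C@@H](O[Si](C)(C)C(C)(C)C)CC[C@@H](C(=O)OC(C)(C)C)[C@@]21C
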